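**Plan**
Cuts: (a) the aryl–C(=O) bond of the ketone; (b) the benzylic O1–C2 ether bond of the oxolane; (c) C4–C5; (d) C2–C3.
Enabling feature: the ketone carbon on C4 and the oxygen of the CH2OH on C3 are 1,4-related (γ-hydroxy ketone, O–CH2–C3–C4–C=O). Both can therefore be stored in one γ-lactone cis-fused to the oxolane ring (3,7-dioxabicyclo[3.3.0]octan-2-one) and released by one aryllithium.
Forward: a succinate aldol with O-benzylsyringaldehyde closes temporary lactone ring A (oxygen on C2), and formaldehyde adds C5. Borane and then acid trade ring A for oxolane ring B plus lactone ring C, the aryllithium opens ring C, and hydrogenolysis frees both phenols.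
Stereochemistry: C2 and C3 are set together by one Evans syn aldol (purchased (S)-4-benzyloxazolidinone). C4 is relayed from C3 by anti hydroxymethylation, is held cis in the bicycle, and is reset to the all-trans array by base equilibration in the coupling flask.

Key step: step 8

Remark: the SMILES is read as the all-trans (2S,3R,4S) oxolane. The target locants O1, C2 (aryl), C3 (CH2OH), C4 (aroyl) and C5 (CH2) are kept for these atoms in every intermediate. Ar = 4-(benzyloxy)-3,5-dimethoxyphenyl.

**Step 1**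
Reactants: 1 syringaldehyde (4-hydroxy-3,5-dimethoxybenzaldehyde)
Product: 2 4-(benzyloxy)-3,5-dimethoxybenzaldehyde
Conditions: BnBr, K2CO3, DMF, 60 °C
Reagents that add atoms: benzyl bromide, BrCc1ccccc1
Why: Williamson ether synthesis on the acidic phenol gives a benzyl ether that should survive the boron, amide base, borane, acid and organolithium steps and is removed only at the end.

**Step 2**
Reactants: 3 (S)-4-benzyl-1,3-oxazolidin-2-one; 4 methyl 4-chloro-4-oxobutanoate
Product: 5 methyl 4-[(4S)-4-benzyl-2-oxo-1,3-oxazolidin-3-yl]-4-oxobutanoate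
Conditions: Et3N, DMAP (cat.), CH2Cl2, 0 °C to rt
Reagents that add atoms: none
Why: DMAP-catalysed N-acylation of the oxazolidinone by the acid chloride gives the imide, whose CH2 next to the imide carbonyl is the position a boron triflate enolises in preference to the ester side; no stereocentre is formed.

**Step 3**
Reactants: 5 succinyl imide; 2 4-(benzyloxy)-3,5-dimethoxybenzaldehyde
Product: 8 (4S)-4-benzyl-3-{[(2S,3S)-2-Ar-5-oxooxolan-3-yl]carbonyl}-1,3-oxazolidin-2-one, via boron enolate 6 (not isolated), via open syn aldol 7 (not isolated)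
Conditions: Bu2BOTf, Et3N, CH2Cl2, 0 °C; 2, −78 to 0 °C; H2O2, pH 7 buffer, MeOH, 0 °C; PPTS (cat.), CH2Cl2, rt
Reagents that add atoms: none
Why: Evans syn aldol reaction, in which the (Z)-boron enolate reacts through a closed chair transition state on the face away from the auxiliary benzyl group, so that C2 and C3 are set together, and the syn hydroxy ester then lactonises (5-exo-trig) to the 2,3-trans lactone ring A.

**Step 4**
Reactants: 8 lactone imide
Product: 10 (2S,3S)-2-Ar-5-oxooxolane-3-carboxylic acid, via peroxy acid 9 (not isolated)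
Conditions: LiOH, H2O2, THF–H2O, 0 °C; aq Na2SO3; HCl to pH 2
Reagents that add atoms: hydrogen peroxide (acting as LiOOH), OO
Why: Hydroperoxide cleavage of an N-acyl oxazolidinone attacks the exocyclic carbonyl selectively, any opened lactone re-closes on acidification, and neither stereocentre is touched.

**Step 5**
Reactants: 10 lactone acid
Product: 12 (2S,3S,4R)-2-Ar-4-(hydroxymethyl)-5-oxooxolane-3-carboxylic acid, via disodium dianion 11 (not isolated)
Conditions: NaN(SiMe3)2 (2.2 equiv), THF, −78 °C; CH2O (gas, from cracked paraformaldehyde), −78 to −40 °C; aq HCl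
Reagents that add atoms: formaldehyde, C=O
Why: Aldol-type α-hydroxymethylation of a lactone enolate, in which the carboxylate keeps C3–H from being removed, the enolate forms at C4, and formaldehyde approaches anti to the neighbouring C3 carboxylate, so C4 is set by substrate control as in the known α-alkylations of paraconic acid dianions.

**Step 6**
Reactants: 12 hydroxymethyl lactone acid
Product: 15 (3aR,4S,6aR)-4-Ar-tetrahydro-1H,3H-furo[3,4-c]furan-1-one, via diol lactone 13 (not isolated), via rearranged lactone diol 14 (not isolated)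
Conditions: BH3·SMe2, THF, 0 °C to rt; MeOH; then p-TsOH·H2O (cat.), CH2Cl2 (dilute), rt
Reagents that add atoms: none
Why: Borane reduces the free acid much faster than the lactone (chemoselective acid reduction), and acid then drives acyl migration to the primary C3 carbinol (translactonisation) and an SN1-type benzylic etherification in which the C5 hydroxyl closes oxolane ring B (5-exo attack on the alkoxy-stabilised benzylic cation), as known from furofuran lignan chemistry; C3 and C4 are untouched, only the cis-fused bicycle can form, and reversible ionisation leaves the aryl group on the convex face, which is the C2 configuration already set by the aldol.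

**Step 7**
Reactants: 16 4-bromo-2,6-dimethoxyphenol
Product: 17 2-(benzyloxy)-5-bromo-1,3-dimethoxybenzene
Conditions: BnBr, K2CO3, DMF, 60 °C
Reagents that add atoms: benzyl bromide, BrCc1ccccc1
Why: Williamson ether synthesis masks the acidic phenol so that the bromide can be turned into an aryllithium.

**Step 8**
Reactants: 17 2-(benzyloxy)-5-bromo-1,3-dimethoxybenzene; 15 bicyclic lactone
Product: 21 [(3S,4R,5S)-5-Ar-4-(hydroxymethyl)oxolan-3-yl](Ar)methanone, via aryllithium 18 (not isolated), via lithium lactolate 19 (not isolated), via cis keto alcohol 20 (not isolated)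
Conditions: 17, n-BuLi, THF, −78 °C; 15, −78 °C; MeOH, −78 °C to rt; aq NH4Cl
Reagents that add atoms: none
Why: Bromine–lithium exchange gives 18, which adds to the lactone carbonyl of 15 from the convex face to give the bicyclic lactolate 19; this tetrahedral intermediate should not collapse at −78 °C, so no ketone is exposed to 18 and only one aryl group is transferred. Methanol then frees the hemiketal, which opens to the cis γ-hydroxy ketone 20, and the LiOMe formed in the quench equilibrates C4 through the enolate to the all-trans ketone 21. The closest known reaction types are the addition of aryllithium reagents to γ-butyrolactones (including furofuranone lactones) to give γ-hydroxy aryl ketones, and the base epimerisation of 3-acyl oxolanes. No ring is closed: helper ring C is opened in the same operation that forms the C–C bond, so ketone and free CH2OH appear together without any protecting-group or redox step. The only lasting stereochemical change is at C4, where thermodynamic control by the neighbouring C3 hydroxymethyl group (and, through it, C2) favours the trans aroyl group, while C2 and C3 carry no acidic hydrogen and the hemiketal carbon disappears. The step needs addition over enolisation, which low temperature and the open convex face should secure, and no β-elimination of O1, which is slow because the C5–O1 bond lies near the nodal plane of the exocyclic enolate (the reverse of a 5-endo-trig closure).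

**Step 9**
Reactants: 21 dibenzyl ether of the target
Product: 22 [(3S,4R,5S)-5-(4-hydroxy-3,5-dimethoxyphenyl)-4-(hydroxymethyl)oxolan-3-yl](4-hydroxy-3,5-dimethoxyphenyl)methanone (target)
Conditions: H2 (1 atm), Pd/C, EtOAc–EtOH, rt, stopped after uptake of two equivalents
Reagents that add atoms: none
Why: Catalytic hydrogenolysis cleaves phenolic benzyl ethers faster than the ring benzylic C2–O1 bond or the conjugated electron-rich aryl ketone in a neutral solvent at one atmosphere, and no stereocentre is involved.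

**Compound list**
1 | syringaldehyde (4-hydroxy-3,5-dimethoxybenzaldehyde) | COc1cc(C=O)cc(OC)c1O | starting material
2 | 4-(benzyloxy)-3,5-dimethoxybenzaldehyde | COc1cc(C=O)cc(OC)c1OCc1ccccc1 | intermediate
3 | (S)-4-benzyl-1,3-oxazolidin-2-one | O=C1N[C@@H](Cc2ccccc2)CO1 | starting material
4 | methyl 4-chloro-4-oxobutanoate | COC(=O)CCC(=O)Cl | starting material
5 | methyl 4-[(4S)-4-benzyl-2-oxo-1,3-oxazolidin-3-yl]-4-oxobutanoate | COC(=O)CCC(=O)N1[C@@H](Cc2ccccc2)COC1=O | intermediate
6 | (Z)-dibutylboron enolate of 5 | COC(=O)C/C=C(\OB(CCCC)CCCC)N1[C@@H](Cc2ccccc2)COC1=O | intermediate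
7 | methyl (3S)-3-{(S)-[4-(benzyloxy)-3,5-dimethoxyphenyl](hydroxy)methyl}-4-[(4S)-4-benzyl-2-oxo-1,3-oxazolidin-3-yl]-4-oxobutanoate | COC(=O)C[C@H](C(=O)N1[C@@H](Cc2ccccc2)COC1=O)[C@H](O)c3cc(OC)c(OCc4ccccc4)c(OC)c3 | intermediate
8 | (4S)-4-benzyl-3-{[(2S,3S)-2-[4-(benzyloxy)-3,5-dimethoxyphenyl]-5-oxooxolan-3-yl]carbonyl}-1,3-oxazolidin-2-one | O=C1C[C@H](C(=O)N2[C@@H](Cc3ccccc3)COC2=O)[C@@H](c4cc(OC)c(OCc5ccccc5)c(OC)c4)O1 | intermediate
9 | (2S,3S)-2-[4-(benzyloxy)-3,5-dimethoxyphenyl]-5-oxooxolane-3-carboperoxoic acid | O=C1C[C@H](C(=O)OO)[C@@H](c2cc(OC)c(OCc3ccccc3)c(OC)c2)O1 | intermediate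
10 | (2S,3S)-2-[4-(benzyloxy)-3,5-dimethoxyphenyl]-5-oxooxolane-3-carboxylic acid | O=C1C[C@H](C(=O)O)[C@@H](c2cc(OC)c(OCc3ccccc3)c(OC)c2)O1 | intermediate
11 | disodium carboxylate/lactone enolate of 10 | [Na+].[Na+].[O-]C1=C[C@H](C([O-])=O)[C@@H](c2cc(OC)c(OCc3ccccc3)c(OC)c2)O1 | intermediate
12 | (2S,3S,4R)-2-[4-(benzyloxy)-3,5-dimethoxyphenyl]-4-(hydroxymethyl)-5-oxooxolane-3-carboxylic acid | O=C1[C@@H](CO)[C@H](C(=O)O)[C@@H](c2cc(OC)c(OCc3ccccc3)c(OC)c2)O1 | intermediate
13 | (3R,4R,5S)-5-[4-(benzyloxy)-3,5-dimethoxyphenyl]-3,4-bis(hydroxymethyl)oxolan-2-one | O=C1[C@@H](CO)[C@H](CO)[C@@H](c2cc(OC)c(OCc3ccccc3)c(OC)c2)O1 | intermediate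
14 | (3R,4R)-4-{(S)-[4-(benzyloxy)-3,5-dimethoxyphenyl](hydroxy)methyl}-3-(hydroxymethyl)oxolan-2-one | O=C1OC[C@H]([C@H](O)c2cc(OC)c(OCc3ccccc3)c(OC)c2)[C@@H]1CO | intermediate
15 | (3aR,4S,6aR)-4-[4-(benzyloxy)-3,5-dimethoxyphenyl]tetrahydro-1H,3H-furo[3,4-c]furan-1-one (cis-fused, aryl exo) | O=C1OC[C@H]2[C@@H]1CO[C@@H]2c3cc(OC)c(OCc4ccccc4)c(OC)c3 | intermediate
16 | 4-bromo-2,6-dimethoxyphenol | COc1cc(Br)cc(OC)c1O | starting material
17 | 2-(benzyloxy)-5-bromo-1,3-dimethoxybenzene | COc1cc(Br)cc(OC)c1OCc1ccccc1 | intermediate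
18 | [4-(benzyloxy)-3,5-dimethoxyphenyl]lithium | [Li]c1cc(OC)c(OCc2ccccc2)c(OC)c1 | intermediate
19 | lithium (1S,3aR,4S,6aR)-1,4-bis[4-(benzyloxy)-3,5-dimethoxyphenyl]hexahydrofuro[3,4-c]furan-1-olate (new aryl exo) | [Li]O[C@]1(c3cc(OC)c(OCc4ccccc4)c(OC)c3)OC[C@H]2[C@@H]1CO[C@@H]2c5cc(OC)c(OCc6ccccc6)c(OC)c5 | intermediate
20 | [(3R,4R,5S)-5-[4-(benzyloxy)-3,5-dimethoxyphenyl]-4-(hydroxymethyl)oxolan-3-yl][4-(benzyloxy)-3,5-dimethoxyphenyl]methanone (3,4-cis) | COc1cc(C(=O)[C@H]2CO[C@H](c3cc(OC)c(OCc4ccccc4)c(OC)c3)[C@H]2CO)cc(OC)c1OCc1ccccc1 | intermediate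
21 | [(3S,4R,5S)-5-[4-(benzyloxy)-3,5-dimethoxyphenyl]-4-(hydroxymethyl)oxolan-3-yl][4-(benzyloxy)-3,5-dimethoxyphenyl]methanone (all-trans) | COc1cc(C(=O)[C@@H]2CO[C@H](c3cc(OC)c(OCc4ccccc4)c(OC)c3)[C@H]2CO)cc(OC)c1OCc1ccccc1 | intermediate
22 | [(3S,4R,5S)-5-(4-hydroxy-3,5-dimethoxyphenyl)-4-(hydroxymethyl)oxolan-3-yl](4-hydroxy-3,5-dimethoxyphenyl)methanone | COc1cc(C(=O)[C@@H]2CO[C@H](c3cc(OC)c(O)c(OC)c3)[C@H]2CO)cc(OC)c1O | target

**Step count:** 9 steps in total. The longest linear sequence is 7 steps (1, 3, 4, 5, 6, 8, 9).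

**Steps most likely to fail**

Step 8. The aryllithium may enolise the lactone instead of adding. The lactolate may collapse early and take up a second aryl group. The coupling and the epimerisation may also interfere with each other in one flask. Fallback: starting from 15, i-Bu2AlH (toluene, −78 °C) gives the bicyclic lactol F1. Two equivalents of 18 add to its hydroxy aldehyde form to give the benzylic carbinol diol F2, as a pair of epimers at the carbinol carbon. MnO2 in CH2Cl2 oxidises only the benzylic alcohol. This returns to the route at 20, which is isolated and equilibrated to 21 with DBU in toluene.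

Step 6. The benzylic cation may be lost to intermolecular Friedel–Crafts attack on another electron-rich ring, or ionisation may be too slow because the 4-alkoxy group is twisted out of conjugation. Fallback (anionic quinone methide route instead of a cation): starting from 13, brief hydrogenolysis (H2, Pd/C, EtOAc) frees the phenol diol lactone F3. K2CO3 in MeCN then expels the benzylic carboxylate from the phenolate to give the p-quinone methide F4. The C5 hydroxyl adds to it in a 5-exo-trig 1,6-addition to give the cis hydroxy acid F5. Acidification lactonises this to the phenolic bicyclic lactone F6, and BnBr with K2CO3 returns to the route at 15.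

Step 5. The dianion may be poorly soluble or sluggish. The aldol product may lose water to give the α-methylene lactone. Facial selectivity next to a small carboxylate may also be poor. Fallback (reduce and protect first, then use a neutral lactone with a bulky neighbour): starting from 10, BH3·SMe2 gives the hydroxymethyl lactone F7, and TBSCl with imidazole gives the silyl ether F8. LiN(i-Pr)2 (THF, −78 °C) forms the lithium enolate F9, and formaldehyde gas gives the anti hydroxymethyl silyl ether F10. p-TsOH·H2O in CH2Cl2 removes the silyl group and returns to the route at 13, which goes on to 15 in the same flask.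

**Further compounds**
F1 | step 8 | (3aR,4S,6aR)-4-[4-(benzyloxy)-3,5-dimethoxyphenyl]hexahydrofuro[3,4-c]furan-1-ol (anomers) | OC1OC[C@H]2[C@@H]1CO[C@@H]2c3cc(OC)c(OCc4ccccc4)c(OC)c3
F2 | step 8 | [(3R,4R,5S)-5-[4-(benzyloxy)-3,5-dimethoxyphenyl]-4-(hydroxymethyl)oxolan-3-yl][4-(benzyloxy)-3,5-dimethoxyphenyl]methanol (carbinol epimers) | OC(c1cc(OC)c(OCc2ccccc2)c(OC)c1)[C@H]3CO[C@H](c4cc(OC)c(OCc5ccccc5)c(OC)c4)[C@H]3CO
F3 | step 6 | (3R,4R,5S)-5-(4-hydroxy-3,5-dimethoxyphenyl)-3,4-bis(hydroxymethyl)oxolan-2-one | O=C1[C@@H](CO)[C@H](CO)[C@@H](c2cc(OC)c(O)c(OC)c2)O1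
F4 | step 6 | (2R,3R)-4-(3,5-dimethoxy-4-oxocyclohexa-2,5-dien-1-ylidene)-2,3-bis(hydroxymethyl)butanoic acid | OC(=O)[C@@H](CO)[C@H](CO)C=C1C=C(OC)C(=O)C(OC)=C1
F5 | step 6 | (3R,4R,5S)-5-(4-hydroxy-3,5-dimethoxyphenyl)-4-(hydroxymethyl)oxolane-3-carboxylic acid | OC(=O)[C@H]1CO[C@H](c2cc(OC)c(O)c(OC)c2)[C@H]1CO
F6 | step 6 | (3aR,4S,6aR)-4-(4-hydroxy-3,5-dimethoxyphenyl)tetrahydro-1H,3H-furo[3,4-c]furan-1-one | O=C1OC[C@H]2[C@@H]1CO[C@@H]2c3cc(OC)c(O)c(OC)c3
F7 | step 5 | (4R,5S)-5-[4-(benzyloxy)-3,5-dimethoxyphenyl]-4-(hydroxymethyl)oxolan-2-one | O=C1C[C@H](CO)[C@@H](c2cc(OC)c(OCc3ccccc3)c(OC)c2)O1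
F8 | step 5 | (4R,5S)-5-[4-(benzyloxy)-3,5-dimethoxyphenyl]-4-{[(tert-butyldimethylsilyl)oxy]methyl}oxolan-2-one | O=C1C[C@H](CO[Si](C)(C)C(C)(C)C)[C@@H](c2cc(OC)c(OCc3ccccc3)c(OC)c2)O1
F9 | step 5 | lithium enolate of F8 | [Li]OC1=C[C@H](CO[Si](C)(C)C(C)(C)C)[C@@H](c2cc(OC)c(OCc3ccccc3)c(OC)c2)O1
F10 | step 5 | (3R,4R,5S)-5-[4-(benzyloxy)-3,5-dimethoxyphenyl]-4-{[(tert-butyldimethylsilyl)oxy]methyl}-3-(hydroxymethyl)oxolan-2-one | O=C1[C@@H](CO)[C@H](CO[Si](C)(C)C(C)(C)C)[C@@H](c2cc(OC)c(OCc3ccccc3)c(OC)c2)O1
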